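## Retrosynthetic overview

1. Target 37 ⇐ hydrogenolysis of heptabenzyl ether 36; the second five-membered ring of the bicyclo[3.3.0] core ⇐ spiro-epoxide 32 by a Meinwald / Friedel–Crafts / phenol-arylation cascade (phenol supplies the last 4-hydroxyphenyl).
2. Indanone 30 ⇐ key step: intramolecular vinylogous Michael (1,6-) addition of a ketone enol to a p-quinone methide, both unmasked from alkylidene-phthalan 27.
3. 27 ⇐ Horner–Wadsworth–Emmons union of phthalan phosphonate 26 (ring A plus one 4-hydroxyphenyl) with dihydrobenzofuran aldehyde 15.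
4. 15 ⇐ enantioselective Rh-carbene C–H insertion of a diaryldiazomethane (from bromide 5 and nitrile 7), then acid epimerisation to trans.
5. Ring order: dihydrobenzofuran → indanone ring (Michael) → second cyclopentane (Friedel–Crafts).

Assumption: the sense of induction of (R)-TRIP (step 18) is assigned by analogy; if this catalyst is the wrong antipode, its commercial enantiomer is used. Both antipodes of Rh2(PTAD)4 (step 6) are commercial, and the one that delivers 12 is taken.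
Abbreviations: Ar* = (2S,3S)-4-(benzyloxy)-2-[4-(benzyloxy)phenyl]-3-[3,5-bis(benzyloxy)phenyl]-2,3-dihydro-1-benzofuran-6-yl; TBS = tert-butyldimethylsilyl.

## Route

Step 1
Reactants: 1 methyl 4-bromo-3,5-dihydroxybenzoate; 2 4-(benzyloxy)benzyl chloride (2.2 equiv)
Product: 3 methyl 4-bromo-3,5-bis{[4-(benzyloxy)phenyl]methoxy}benzoate
Conditions: K2CO3, NaI (cat.), DMF, 60 °C
Reagents that add atoms: none
Why: Williamson etherification of the two equivalent phenols; one benzylic CH2 later becomes C-2 of the dihydrobenzofuran.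

Step 2
Reactants: 3 methyl 4-bromo-3,5-bis{[4-(benzyloxy)phenyl]methoxy}benzoate
Product: 4 (4-bromo-3,5-bis{[4-(benzyloxy)phenyl]methoxy}phenyl)methanol
Conditions: DIBAL-H, CH2Cl2, −78 → 0 °C; Rochelle salt
Reagents that add atoms: none
Why: Hydride reduction of the ester to the benzylic alcohol leaves the aryl bromide and the ethers intact.

Step 3
Reactants: 4 (4-bromo-3,5-bis{[4-(benzyloxy)phenyl]methoxy}phenyl)methanol
Product: 5 tert-butyl[(4-bromo-3,5-bis{[4-(benzyloxy)phenyl]methoxy}phenyl)methoxy]dimethylsilane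
Conditions: TBSCl, imidazole, DMF, 23 °C
Reagents that add atoms: tert-butyldimethylsilyl chloride, CC(C)(C)[Si](C)(C)Cl
Why: Silylation masks the alcohol against the organolithium and the MnO2 oxidation that follow.

Step 4
Reactants: 6 3,5-dihydroxybenzonitrile
Product: 7 3,5-bis(benzyloxy)benzonitrile
Conditions: BnBr, K2CO3, DMF, 23 °C
Reagents that add atoms: benzyl bromide, BrCc1ccccc1
Why: Williamson O-benzylation of both phenols.

Step 5
Reactants: 5 tert-butyl[(4-bromo-3,5-bis{[4-(benzyloxy)phenyl]methoxy}phenyl)methoxy]dimethylsilane; 7 3,5-bis(benzyloxy)benzonitrile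
Product: 10 [2,6-bis{[4-(benzyloxy)phenyl]methoxy}-4-(TBS-oxymethyl)phenyl][3,5-bis(benzyloxy)phenyl]methanone hydrazone, via aryllithium 8 (not isolated), via N–H ketimine 9 (not isolated)
Conditions: n-BuLi, THF, −78 °C; 7, −78 → 0 °C; then N2H4·H2O, AcOH, EtOH, 60 °C
Reagents that add atoms: hydrazine (hydrate), NN
Why: Bromine–lithium exchange (faster than benzylic deprotonation at −78 °C) gives a 2,6-dialkoxyaryllithium that adds once to the nitrile, and transimination of the ketimine avoids condensing hydrazine with a di-ortho-substituted benzophenone.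

Step 6
Reactants: 10 diaryl ketone hydrazone
Product: 12 tert-butyl{[(2R,3S)-2-[4-(benzyloxy)phenyl]-4-{[4-(benzyloxy)phenyl]methoxy}-3-[3,5-bis(benzyloxy)phenyl]-2,3-dihydro-1-benzofuran-6-yl]methoxy}dimethylsilane, via diaryldiazomethane 11 (not isolated)
Conditions: MnO2, MeCN, 23 °C, filter; Rh2(PTAD)4 (1 mol %, whichever enantiomer gives 3S), 0 → 23 °C
Reagents that add atoms: none
Why: Hydrazone dehydrogenation, then enantioselective Rh(II) donor/donor-carbene 1,5-C–H insertion into a benzylic O–CH2 (the two arms are equivalent), closes the dihydrobenzofuran as the cis isomer with C-3 set as S by the chiral carboxylate catalyst.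

Step 7
Reactants: 12 cis-dihydrobenzofuran
Product: 13 (2S,3S)-2-[4-(benzyloxy)phenyl]-3-[3,5-bis(benzyloxy)phenyl]-6-(hydroxymethyl)-2,3-dihydro-1-benzofuran-4-ol
Conditions: TFA, anisole, CH2Cl2/H2O, 0 → 23 °C
Reagents that add atoms: none
Why: SN1 ionisation of the p-alkoxybenzylic C2–O bond and re-closure (the two phenol oxygens are equivalent here) gives the thermodynamic trans isomer with C-3 untouched, while the same acid removes the remaining 4-(benzyloxy)benzyl ether (cation trapped by anisole) and the TBS ether.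

Step 8
Reactants: 13 trans-dihydrobenzofuran phenol alcohol
Product: 14 [(2S,3S)-4-(benzyloxy)-2-[4-(benzyloxy)phenyl]-3-[3,5-bis(benzyloxy)phenyl]-2,3-dihydro-1-benzofuran-6-yl]methanol
Conditions: BnBr (1.1 equiv), K2CO3, acetone, 50 °C
Reagents that add atoms: benzyl bromide, BrCc1ccccc1
Why: Chemoselective Williamson benzylation of the phenol over the benzylic alcohol; the ether later prevents furan re-closure on this oxygen and shields C-5.

Step 9
Reactants: 14 benzylic alcohol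
Product: 15 (2S,3S)-4-(benzyloxy)-2-[4-(benzyloxy)phenyl]-3-[3,5-bis(benzyloxy)phenyl]-2,3-dihydro-1-benzofuran-6-carbaldehyde (Ar*–CHO)
Conditions: MnO2, CH2Cl2, 23 °C
Reagents that add atoms: none
Why: MnO2 oxidises only the benzylic alcohol and touches no stereocentre.

Step 10
Reactants: 16 methyl 3,5-dihydroxybenzoate
Product: 17 methyl 3,5-bis(benzyloxy)benzoate
Conditions: BnBr, K2CO3, DMF, 23 °C
Reagents that add atoms: benzyl bromide, BrCc1ccccc1
Why: Williamson O-benzylation of both phenols.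

Step 11
Reactants: 17 methyl 3,5-bis(benzyloxy)benzoate
Product: 18 methyl 3,5-bis(benzyloxy)-2-iodobenzoate
Conditions: NIS (1.05 equiv), TFA (cat.), MeCN, 23 °C
Reagents that add atoms: N-iodosuccinimide, O=C1CCC(=O)N1I
Why: Electrophilic aromatic iodination at C-2 (ortho and para to the two benzyloxy groups), the usual site for 3,5-dialkoxybenzoates.

Step 12
Reactants: 19 4-hydroxybenzaldehyde
Product: 20 4-[(tert-butyldimethylsilyl)oxy]benzaldehyde
Conditions: TBSCl, imidazole, CH2Cl2, 23 °C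
Reagents that add atoms: tert-butyldimethylsilyl chloride, CC(C)(C)[Si](C)(C)Cl
Why: Silylation keeps the phenol from quenching the Grignard reagent.

Step 13
Reactants: 18 methyl 3,5-bis(benzyloxy)-2-iodobenzoate; 20 4-[(tert-butyldimethylsilyl)oxy]benzaldehyde
Product: 22 rac-4,6-bis(benzyloxy)-3-{4-[(tert-butyldimethylsilyl)oxy]phenyl}-2-benzofuran-1(3H)-one, via arylmagnesium chloride 21 (not isolated)
Conditions: i-PrMgCl·LiCl, THF, −40 °C; 20, −40 → 23 °C
Reagents that add atoms: none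
Why: Iodine–magnesium exchange (turbo-Grignard, ester tolerated at −40 °C), aldehyde addition and spontaneous lactonisation give the 3-arylphthalide, whose racemic centre is erased in step 18.

Step 14
Reactants: 22 3-arylphthalide
Product: 23 4,6-bis(benzyloxy)-3-{4-[(tert-butyldimethylsilyl)oxy]phenyl}-1,3-dihydro-2-benzofuran-1-ol
Conditions: DIBAL-H (1.2 equiv), CH2Cl2, −78 °C
Reagents that add atoms: none
Why: Partial reduction of the lactone stops at the lactol, a masked hydroxy-aldehyde.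

Step 15
Reactants: 23 lactol
Product: 25 diethyl (4,6-bis(benzyloxy)-3-{4-[(tert-butyldimethylsilyl)oxy]phenyl}-1,3-dihydro-2-benzofuran-1-yl)phosphonate, via diol phosphonate 24 (not isolated)
Conditions: (EtO)2P(O)H, Et3N (cat.), THF, 40 °C; then CSA (cat.), CH2Cl2, 23 °C
Reagents that add atoms: diethyl phosphite, CCO[PH](=O)OCC
Why: Pudovik addition to the open hydroxy-aldehyde, then acid-catalysed SN1 etherification through the stabilised benzhydryl cation (loss of water), closes the cyclic α-alkoxyphosphonate.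

Step 16
Reactants: 25 silyl-protected phthalan phosphonate
Product: 26 diethyl [4,6-bis(benzyloxy)-3-(4-hydroxyphenyl)-1,3-dihydro-2-benzofuran-1-yl]phosphonate
Conditions: TBAF, AcOH, THF, 0 °C
Reagents that add atoms: none
Why: Buffered fluoride desilylation frees the phenol needed for quinone-methide formation.

Step 17
Reactants: 26 phenol phosphonate; 15 Ar*–CHO
Product: 27 4-[4,6-bis(benzyloxy)-1-(Ar*-methylidene)-1,3-dihydro-2-benzofuran-3-yl]phenol (E/Z and C-3 mixture)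
Conditions: LDA (2.2 equiv), THF, −78 °C; 15, −78 → 23 °C; pH 7 work-up, used crude
Reagents that add atoms: none
Why: Horner–Wadsworth–Emmons olefination of the phenoxide/phosphonate dianion joins the two halves as a cyclic enol ether whose geometry is irrelevant.

Step 18
Reactants: 27 alkylidene-phthalan phenol
Product: 29 (2R,3R)-4,6-bis(benzyloxy)-3-(4-hydroxyphenyl)-2-Ar*-2,3-dihydro-1H-inden-1-one, via p-quinone methide 28 (not isolated)
Conditions: (R)-TRIP (10 mol %), toluene, 5 Å MS, 0 → 23 °C; then Et3N (cat.)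
Reagents that add atoms: none
Why: The chiral phosphoric acid opens the vinylogous hemiacetal C–O bond to a p-quinone methide, and intramolecular vinylogous Michael (1,6-conjugate) addition of the tethered enol carbon to the methide carbon (formally enol-endo, available as a Nazarov-like 4π closure) forms the indanone with C-3 set as R by the phosphate-bound ion pair; C-2 equilibrates to trans and the C-3 epimer is a separable diastereomer.

Step 19
Reactants: 29 indanone phenol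
Product: 30 (2R,3R)-4,6-bis(benzyloxy)-3-[4-(benzyloxy)phenyl]-2-Ar*-2,3-dihydro-1H-inden-1-one
Conditions: BnBr, K2CO3, acetone, 23 °C, argon
Reagents that add atoms: benzyl bromide, BrCc1ccccc1
Why: Selective Williamson O-benzylation of the phenol (as with hydroxy-deoxybenzoins) protects it from the organolithium step and keeps the thermodynamic trans ketone.

Step 20
Reactants: 30 per-benzylated indanone
Product: 32 spiro-epoxide (2R,3R)-4,6-bis(benzyloxy)-3-[4-(benzyloxy)phenyl]-2-Ar*-2,3-dihydrospiro[indene-1,2'-oxirane] (C-1 epimers), via chlorohydrin alkoxide 31 (not isolated)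
Conditions: ICH2Cl, MeLi·LiBr, THF, −78 → 23 °C
Reagents that add atoms: chloroiodomethane, ClCI
Why: In situ chloromethyllithium (more nucleophilic than basic) adds to the enolisable ketone and the chlorohydrin alkoxide closes to the epoxide (carbenoid homologation); the new centre is erased in step 21.

Step 21
Reactants: 32 spiro-epoxide; 33 phenol (10 equiv)
Product: 36 hepta-O-benzyl ether of the target (free OH only on the aryl delivered by phenol), via aldehyde 34 (not isolated), via benzylic alcohol 35 (not isolated)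
Conditions: BF3·OEt2 (20 mol %), CH2Cl2, −78 → −30 °C; then PhOH, −30 → 0 °C
Reagents that add atoms: none
Why: Meinwald rearrangement gives the aldehyde, whose cis epimer (reached via the enol) undergoes intramolecular Friedel–Crafts hydroxyalkylation at C-7 of the dihydrobenzofuran (para to OBn and flanked only by the ring oxygen, whereas C-5 is shielded by the benzyloxy group), which forces the cis ring fusion; the resulting carbinol ionises with loss of water to a doubly activated benzylic cation that is arylated by phenol at its para position from the convex face, so the aryl ends exo.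

Step 22
Reactants: 36 hepta-O-benzyl ether
Product: 37 target CNP0154244.2
Conditions: H2 (1 atm), Pd/C, EtOAc/MeOH, 23 °C
Reagents that add atoms: none
Why: Neutral hydrogenolysis of the seven aryl benzyl ethers leaves the dihydrobenzofuran and all six stereocentres intact.

## Compound list

1 | methyl 4-bromo-3,5-dihydroxybenzoate | COC(=O)c1cc(O)c(Br)c(O)c1 | starting material
2 | 4-(benzyloxy)benzyl chloride | ClCc1ccc(OCc2ccccc2)cc1 | starting material
3 | methyl 4-bromo-3,5-bis{[4-(benzyloxy)phenyl]methoxy}benzoate | COC(=O)c1cc(OCc2ccc(OCc3ccccc3)cc2)c(Br)c(OCc2ccc(OCc3ccccc3)cc2)c1 | intermediate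
4 | (4-bromo-3,5-bis{[4-(benzyloxy)phenyl]methoxy}phenyl)methanol | OCc1cc(OCc2ccc(OCc3ccccc3)cc2)c(Br)c(OCc2ccc(OCc3ccccc3)cc2)c1 | intermediate
5 | TBS ether of 4 | CC(C)(C)[Si](C)(C)OCc1cc(OCc2ccc(OCc3ccccc3)cc2)c(Br)c(OCc2ccc(OCc3ccccc3)cc2)c1 | intermediate
6 | 3,5-dihydroxybenzonitrile | N#Cc1cc(O)cc(O)c1 | starting material
7 | 3,5-bis(benzyloxy)benzonitrile | N#Cc1cc(OCc2ccccc2)cc(OCc2ccccc2)c1 | intermediate
8 | aryllithium from 5 (Li in place of Br) | [Li]c1c(OCc2ccc(OCc3ccccc3)cc2)cc(CO[Si](C)(C)C(C)(C)C)cc1OCc1ccc(OCc2ccccc2)cc1 | intermediate (not isolated)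
9 | N–H diaryl ketimine | N=C(c1cc(OCc2ccccc2)cc(OCc2ccccc2)c1)c1c(OCc2ccc(OCc3ccccc3)cc2)cc(CO[Si](C)(C)C(C)(C)C)cc1OCc1ccc(OCc2ccccc2)cc1 | intermediate (not isolated)
10 | diaryl ketone hydrazone | NN=C(c1cc(OCc2ccccc2)cc(OCc2ccccc2)c1)c1c(OCc2ccc(OCc3ccccc3)cc2)cc(CO[Si](C)(C)C(C)(C)C)cc1OCc1ccc(OCc2ccccc2)cc1 | intermediate
11 | diaryldiazomethane | [N-]=[N+]=C(c1cc(OCc2ccccc2)cc(OCc2ccccc2)c1)c1c(OCc2ccc(OCc3ccccc3)cc2)cc(CO[Si](C)(C)C(C)(C)C)cc1OCc1ccc(OCc2ccccc2)cc1 | intermediate (not isolated)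
12 | (2R,3S)-cis-dihydrobenzofuran, 4-O-[4-(benzyloxy)benzyl], 6-CH2OTBS | CC(C)(C)[Si](C)(C)OCc1cc(OCc3ccc(OCc4ccccc4)cc3)c2c(c1)O[C@@H](c1ccc(OCc3ccccc3)cc1)[C@H]2c1cc(OCc2ccccc2)cc(OCc2ccccc2)c1 | intermediate
13 | (2S,3S)-trans-dihydrobenzofuran, 4-OH, 6-CH2OH | OCc1cc(O)c2c(c1)O[C@H](c1ccc(OCc3ccccc3)cc1)[C@H]2c1cc(OCc2ccccc2)cc(OCc2ccccc2)c1 | intermediate
14 | Ar*–CH2OH | OCc1cc(OCc3ccccc3)c2c(c1)O[C@H](c1ccc(OCc3ccccc3)cc1)[C@H]2c1cc(OCc2ccccc2)cc(OCc2ccccc2)c1 | intermediate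
15 | Ar*–CHO | O=Cc1cc(OCc3ccccc3)c2c(c1)O[C@H](c1ccc(OCc3ccccc3)cc1)[C@H]2c1cc(OCc2ccccc2)cc(OCc2ccccc2)c1 | intermediate
16 | methyl 3,5-dihydroxybenzoate | COC(=O)c1cc(O)cc(O)c1 | starting material
17 | methyl 3,5-bis(benzyloxy)benzoate | COC(=O)c1cc(OCc2ccccc2)cc(OCc2ccccc2)c1 | intermediate
18 | methyl 3,5-bis(benzyloxy)-2-iodobenzoate | COC(=O)c1cc(OCc2ccccc2)cc(OCc2ccccc2)c1I | intermediate
19 | 4-hydroxybenzaldehyde | O=Cc1ccc(O)cc1 | starting material
20 | 4-[(tert-butyldimethylsilyl)oxy]benzaldehyde | O=Cc1ccc(O[Si](C)(C)C(C)(C)C)cc1 | intermediate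
21 | [2,4-bis(benzyloxy)-6-(methoxycarbonyl)phenyl]magnesium chloride | COC(=O)c1cc(OCc2ccccc2)cc(OCc2ccccc2)c1[Mg]Cl | intermediate (not isolated)
22 | rac-3-aryl-4,6-bis(benzyloxy)phthalide | O=C1OC(c2ccc(O[Si](C)(C)C(C)(C)C)cc2)c2c(OCc3ccccc3)cc(OCc3ccccc3)cc12 | intermediate
23 | lactol of 22 (diastereomers, racemic) | OC1OC(c2ccc(O[Si](C)(C)C(C)(C)C)cc2)c2c(OCc3ccccc3)cc(OCc3ccccc3)cc12 | intermediate
24 | open-chain diol α-hydroxyphosphonate (diastereomers) | CCOP(=O)(OCC)C(O)c1cc(OCc2ccccc2)cc(OCc2ccccc2)c1C(O)c1ccc(O[Si](C)(C)C(C)(C)C)cc1 | intermediate (not isolated)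
25 | phthalan-1-phosphonate, aryl O-TBS (diastereomers, racemic) | CCOP(=O)(OCC)C1OC(c2ccc(O[Si](C)(C)C(C)(C)C)cc2)c2c(OCc3ccccc3)cc(OCc3ccccc3)cc12 | intermediate
26 | phthalan-1-phosphonate, free phenol (diastereomers, racemic) | CCOP(=O)(OCC)C1OC(c2ccc(O)cc2)c2c(OCc3ccccc3)cc(OCc3ccccc3)cc12 | intermediate
27 | alkylidene-phthalan enol ether (E/Z, epimers at the phthalan CH; dihydrobenzofuran 2S,3S) | Oc1ccc(cc1)C1OC(=Cc2cc(OCc3ccccc3)c3c(c2)O[C@H](c2ccc(OCc4ccccc4)cc2)[C@H]3c2cc(OCc3ccccc3)cc(OCc3ccccc3)c2)c2cc(OCc3ccccc3)cc(OCc3ccccc3)c12 | intermediate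
28 | p-quinone methide: 4-({2,4-bis(benzyloxy)-6-[2-(Ar*)acetyl]phenyl}methylidene)cyclohexa-2,5-dien-1-one | O=C1C=CC(=Cc2c(OCc3ccccc3)cc(OCc3ccccc3)cc2C(=O)Cc2cc(OCc3ccccc3)c3c(c2)O[C@H](c2ccc(OCc4ccccc4)cc2)[C@H]3c2cc(OCc3ccccc3)cc(OCc3ccccc3)c2)C=C1 | intermediate (not isolated)
29 | (2R,3R)-trans-indanone, free 4-hydroxyphenyl | Oc1ccc([C@@H]2c3c(OCc6ccccc6)cc(OCc6ccccc6)cc3C(=O)[C@H]2c2cc(OCc6ccccc6)c3c(c2)O[C@H](c2ccc(OCc6ccccc6)cc2)[C@H]3c2cc(OCc6ccccc6)cc(OCc6ccccc6)c2)cc1 | intermediate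
30 | (2R,3R)-trans-indanone, all phenols benzylated | c1ccccc1COc1ccc([C@@H]2c3c(OCc6ccccc6)cc(OCc6ccccc6)cc3C(=O)[C@H]2c2cc(OCc6ccccc6)c3c(c2)O[C@H](c2ccc(OCc6ccccc6)cc2)[C@H]3c2cc(OCc6ccccc6)cc(OCc6ccccc6)c2)cc1 | intermediate
31 | chlorohydrin (lithium alkoxide in the flask; C-1 epimers) | c1ccccc1COc1ccc([C@@H]2c3c(OCc6ccccc6)cc(OCc6ccccc6)cc3C(O)(CCl)[C@H]2c2cc(OCc6ccccc6)c3c(c2)O[C@H](c2ccc(OCc6ccccc6)cc2)[C@H]3c2cc(OCc6ccccc6)cc(OCc6ccccc6)c2)cc1 | intermediate (not isolated)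
32 | spiro-epoxide (C-1 epimers) | c1ccccc1COc1ccc([C@@H]2c3c(OCc6ccccc6)cc(OCc6ccccc6)cc3C7(CO7)[C@H]2c2cc(OCc6ccccc6)c3c(c2)O[C@H](c2ccc(OCc6ccccc6)cc2)[C@H]3c2cc(OCc6ccccc6)cc(OCc6ccccc6)c2)cc1 | intermediate
33 | phenol | Oc1ccccc1 | starting material
34 | indane-1-carbaldehyde (C-1 epimers) | c1ccccc1COc1ccc([C@@H]2c3c(OCc6ccccc6)cc(OCc6ccccc6)cc3C(C=O)[C@H]2c2cc(OCc6ccccc6)c3c(c2)O[C@H](c2ccc(OCc6ccccc6)cc2)[C@H]3c2cc(OCc6ccccc6)cc(OCc6ccccc6)c2)cc1 | intermediate (not isolated)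
35 | cyclised benzylic alcohol (cis-fused core, OH in place of the last aryl, carbinol epimers) | c1ccccc1COc1ccc([C@@H]2c3c(OCc6ccccc6)cc(OCc6ccccc6)cc3[C@H]3C(O)c4c(cc(OCc6ccccc6)c5c4O[C@H](c4ccc(OCc6ccccc6)cc4)[C@H]5c4cc(OCc6ccccc6)cc(OCc6ccccc6)c4)[C@@H]23)cc1 | intermediate (not isolated)
36 | hepta-O-benzyl ether of the target (only the phenol-derived aryl carries free OH) | c1ccccc1COc1ccc([C@@H]2c3c(OCc6ccccc6)cc(OCc6ccccc6)cc3[C@H]3[C@H](c4ccc(O)cc4)c4c(cc(OCc6ccccc6)c5c4O[C@H](c4ccc(OCc6ccccc6)cc4)[C@H]5c4cc(OCc6ccccc6)cc(OCc6ccccc6)c4)[C@@H]23)cc1 | intermediate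
37 | CNP0154244.2 | Oc1ccc([C@@H]2c3c(O)cc(O)cc3[C@H]3[C@H](c4ccc(O)cc4)c4c(cc(O)c5c4O[C@H](c4ccc(O)cc4)[C@H]5c4cc(O)cc(O)c4)[C@@H]23)cc1 | target

## Summary

Total step count: 22.
Longest linear sequence: 14 steps (1, 2, 3, 5, 6, 7, 8, 9, 17, 18, 19, 20, 21, 22).

## Steps most likely to fail

**Step 6 (with the epimerisation in step 7).** The carbene precursor is di-ortho-substituted, and ionisation in step 7 could erode ee by elimination. The fallback sets out from 5 and 7 and comes back at 13. The nitrile adduct 9 is hydrolysed with aqueous HCl to the diaryl ketone F1. Corey–Chaykovsky epoxidation (Me3S+ I−, KOt-Bu, DMSO) gives the diaryl epoxide F2, and ZnI2 rearranges it to the diarylacetaldehyde F3. Commercial 4-(benzyloxy)phenylmagnesium bromide gives the alcohol F4. TFA/anisole then removes both 4-(benzyloxy)benzyl ethers and the TBS group and closes the p-alkoxybenzylic cation onto a phenol. This gives the trans-dihydrobenzofuran as a racemate, 13 together with its (2R,3R)-enantiomer F5, which is resolved by preparative chiral SFC.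

**Step 18.** Quinone-methide generation or catalyst control at C-3 may fail. The fallback sets out from 26 and comes back at 30. The phenol is benzylated (BnBr, K2CO3) to the O-benzyl phosphonate F6. Olefination with 15 gives the O-benzyl enol ether F7. Sc(OTf)3 (10 mol %, CH2Cl2, −40 °C) ionises it to the p-benzyloxybenzhydryl cation, which closes with the enol (Nazarov-type cation–enol cyclisation) without a chiral catalyst. This gives 30 and its (2S,3S)-indanone epimer F8; they are diastereomers because of the fixed dihydrobenzofuran and are separated by chromatography.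

**Step 21.** The epoxide rearrangement, the C-7 versus C-5 selectivity or the phenol trapping may fail. The fallback sets out from 30 and comes back at 37. Petasis methylenation (Cp2TiMe2, toluene, 70 °C) gives the exocyclic alkene F9. 9-BBN then NaOH/H2O2 gives the cis primary alcohol F10, with H delivered anti to the C-2 aryl. Dess–Martin oxidation gives the cis aldehyde F11. 4-(Benzyloxy)phenylmagnesium bromide at −78 °C gives the diaryl carbinol F12. Catalytic Bi(OTf)3 forms the bulkier, reversibly formed p-alkoxybenzylic cation, which closes onto C-7 to the octabenzyl ether F13. Hydrogenolysis as in step 22 gives 37.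

## Further compounds

F1 | step 6 | [2,6-bis{[4-(benzyloxy)phenyl]methoxy}-4-(TBS-oxymethyl)phenyl][3,5-bis(benzyloxy)phenyl]methanone | O=C(c1cc(OCc2ccccc2)cc(OCc2ccccc2)c1)c1c(OCc2ccc(OCc3ccccc3)cc2)cc(CO[Si](C)(C)C(C)(C)C)cc1OCc1ccc(OCc2ccccc2)cc1
F2 | step 6 | rac-2,2-diaryloxirane from F1 | C1OC1(c1cc(OCc2ccccc2)cc(OCc2ccccc2)c1)c1c(OCc2ccc(OCc3ccccc3)cc2)cc(CO[Si](C)(C)C(C)(C)C)cc1OCc1ccc(OCc2ccccc2)cc1
F3 | step 6 | rac-2,2-diarylacetaldehyde | O=CC(c1cc(OCc2ccccc2)cc(OCc2ccccc2)c1)c1c(OCc2ccc(OCc3ccccc3)cc2)cc(CO[Si](C)(C)C(C)(C)C)cc1OCc1ccc(OCc2ccccc2)cc1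
F4 | step 6 | 1-[4-(benzyloxy)phenyl]-2,2-diarylethanol (diastereomers, racemic) | OC(c1ccc(OCc2ccccc2)cc1)C(c1cc(OCc2ccccc2)cc(OCc2ccccc2)c1)c1c(OCc2ccc(OCc3ccccc3)cc2)cc(CO[Si](C)(C)C(C)(C)C)cc1OCc1ccc(OCc2ccccc2)cc1
F5 | step 6 | (2R,3R)-enantiomer of 13 | OCc1cc(O)c2c(c1)O[C@@H](c1ccc(OCc3ccccc3)cc1)[C@@H]2c1cc(OCc2ccccc2)cc(OCc2ccccc2)c1
F6 | step 18 | diethyl {4,6-bis(benzyloxy)-3-[4-(benzyloxy)phenyl]-1,3-dihydro-2-benzofuran-1-yl}phosphonate (diastereomers, racemic) | CCOP(=O)(OCC)C1OC(c2ccc(OCc3ccccc3)cc2)c2c(OCc3ccccc3)cc(OCc3ccccc3)cc12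
F7 | step 18 | O-benzyl analogue of enol ether 27 (E/Z, epimers at the phthalan CH) | c1ccccc1COc1ccc(cc1)C1OC(=Cc2cc(OCc3ccccc3)c3c(c2)O[C@H](c2ccc(OCc4ccccc4)cc2)[C@H]3c2cc(OCc3ccccc3)cc(OCc3ccccc3)c2)c2cc(OCc3ccccc3)cc(OCc3ccccc3)c12
F8 | step 18 | (2S,3S)-indanone epimer of 30 (dihydrobenzofuran unchanged 2S,3S) | c1ccccc1COc1ccc([C@H]2c3c(OCc6ccccc6)cc(OCc6ccccc6)cc3C(=O)[C@@H]2c2cc(OCc6ccccc6)c3c(c2)O[C@H](c2ccc(OCc6ccccc6)cc2)[C@H]3c2cc(OCc6ccccc6)cc(OCc6ccccc6)c2)cc1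
F9 | step 21 | 1-methylidene-indane from 30 | c1ccccc1COc1ccc([C@@H]2c3c(OCc6ccccc6)cc(OCc6ccccc6)cc3C(=C)[C@H]2c2cc(OCc6ccccc6)c3c(c2)O[C@H](c2ccc(OCc6ccccc6)cc2)[C@H]3c2cc(OCc6ccccc6)cc(OCc6ccccc6)c2)cc1
F10 | step 21 | 1-(hydroxymethyl)indane, CH2OH cis to the C-2 aryl | c1ccccc1COc1ccc([C@@H]2c3c(OCc6ccccc6)cc(OCc6ccccc6)cc3[C@@H](CO)[C@H]2c2cc(OCc6ccccc6)c3c(c2)O[C@H](c2ccc(OCc6ccccc6)cc2)[C@H]3c2cc(OCc6ccccc6)cc(OCc6ccccc6)c2)cc1
F11 | step 21 | cis-indane-1-carbaldehyde (single C-1 epimer of 34) | c1ccccc1COc1ccc([C@@H]2c3c(OCc6ccccc6)cc(OCc6ccccc6)cc3[C@@H](C=O)[C@H]2c2cc(OCc6ccccc6)c3c(c2)O[C@H](c2ccc(OCc6ccccc6)cc2)[C@H]3c2cc(OCc6ccccc6)cc(OCc6ccccc6)c2)cc1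
F12 | step 21 | [4-(benzyloxy)phenyl](cis-indan-1-yl)methanol (carbinol epimers) | c1ccccc1COc1ccc([C@@H]2c3c(OCc6ccccc6)cc(OCc6ccccc6)cc3[C@@H](C(O)c4ccc(OCc6ccccc6)cc4)[C@H]2c2cc(OCc6ccccc6)c3c(c2)O[C@H](c2ccc(OCc6ccccc6)cc2)[C@H]3c2cc(OCc6ccccc6)cc(OCc6ccccc6)c2)cc1
F13 | step 21 | octa-O-benzyl ether of the target | c1ccccc1COc1ccc([C@@H]2c3c(OCc6ccccc6)cc(OCc6ccccc6)cc3[C@H]3[C@H](c4ccc(OCc6ccccc6)cc4)c4c(cc(OCc6ccccc6)c5c4O[C@H](c4ccc(OCc6ccccc6)cc4)[C@H]5c4cc(OCc6ccccc6)cc(OCc6ccccc6)c4)[C@@H]23)cc1
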